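Readings and results are calculated on assumed constants.

I compare green and teal by the share of G left, not by c(G). Green and teal start from the same c(E), and at 25.0 min green keeps 88.6% of its G and teal 88.4%, although teal holds twice the c(G). So up to that reading the loss of G looks pseudo-first-order, and I count in half-lives, knowing that this is read from the early part of the runs.

| flask | G | E | remark | time |
|---|---|---|---|---|
| green | 47 mM | 1.41 mM | the very flask that is asked about, followed so far |  |
| teal | 94 mM | 1.41 mM | run made earlier |  |
| flask | 47 mM | 1.41 mM |  | 3.0 h |

- green (time / min: G / %, D / %): 2.00: 99.6, 1.4; 6.00: 96.6, 3.7; 12.0: 92.6, 5.8; 20.0: 93.0, 8.9; 25.0: 88.6, 8.0; 30.0: 88.7, 12.3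
- teal (time / min: G / %, D / %): 8.00: 97.0, 3.5; 25.0: 88.4, 11.6; 40.0: 81.0, 16.5; 60.0: 75.0, 22.2; 90.0: 61.8, 30.3; 120: 50.3, 35.3

(scatter of a reading: 1 percentage point)

- E is the free proton; pH is minus the decimal logarithm of its molar concentration
- the earlier runs were read with a standard deviation of 1 percentage point

* part of the G that has reacted at 3.0 h
* pH of the solution at 3.0 h

Teal has 50.3% of its G left at 120 min, which gives the half-life of G, the time in which the share of G left halves, as 2.02 h. Green's 3.0 h is then 1.49 half-lives, so I reckon 35.7% of the G left and 64.3% reacted. Teal's reading at 25.0 min gives a longer half-life, 2.34 h. That gap is a reading with scatter, but teal may be quickening, and green holds less G, so I treat my figure as the upper side. No reading shows E, so I reckon no pH.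

The forecast says 63% reacted, a little below mine, and pH 2.75: “Constant k gives 58% reacted; mild acceleration gives about 63%”.

    G + E → L + E + D (k = 140 /M/h)
    L ⇌ J + E, settled at all times (K = 5.00 × 10⁻⁵ M)
    G → L + D (k = 0.0690 /h)
    D → Z (k = 0.310 /h)

The flask gives 62.2% reacted and pH 2.68. By then E stands at 148% of its charge. My 1.49 half-lives of 2.02 h promised 35.7% of the G left, and 38% is left. The neighbour charged with 12 mM of G runs for the same time, so the same count promises it 35.7% too; it keeps 43% of its G, with E at 115% of its charge.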